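## Structural features

Target 15 is a monocyclic 1,2-dioxane (ring atoms O1, O2, C3, C4, C5, C6) substituted only at C3 and C6. C6 is a fully substituted peroxyketal carbon that carries O1, a methoxy group, C5 and a sixteen-carbon chain, (CH2)3–C≡C–CH=CH–n-C9H19, in which an E alkene is conjugated to the alkyne. C3 is a secondary peroxide carbon that carries O2, H and a CH2CO2H arm, so the carboxyl carbon stands 1,3 to O2. The SMILES decodes as 3S,6R; the two stereocentres face each other 1,4 across the ring with OMe cis to CH2CO2H, which in the chair means axial (anomeric) OMe and both carbon substituents equatorial, the thermodynamically preferred configuration at C6 for a given C3. Fragile groups are the O–O bond (low-valent metals, phosphines, hydrides), the acid-labile peroxyketal, the enyne (ozone, diimide, hydrometalation) and the β-peroxy carbonyl unit, which in ester form can reopen by E1cB. The real difficulty is the absolute configuration of C3, a C–O–O stereocentre that a conjugate addition would create from a planar carbon with no element of control, together with closing the peroxide ring under conditions that spare ketal and acid. The key step exploits the triad O2–C3–CH2–CO2H: it is the seco form of a β-lactone whose alkyl C–O bond lies exactly where the C3–O2 bond is wanted, so a hydroperoxide on C6, tethered through C5–C4, can displace the lactone oxygen at C3 with inversion and set the acid free in the same event, after which the anomeric preference at C6 lets both C6 epimers converge. In one sentence: the 1,2-dioxane of 10 is closed when the C6 α-methoxy hydroperoxide of 9 opens an enantioenriched β-lactone at its alkyl–oxygen bond.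

## Logic of the disconnections

15 ⇒ 11 + 14. The C(sp)–C(sp2) bond between the alkyne and the E alkene is cut. The whole lipophilic tail then arrives in the last step, so no ozone ever meets the enyne, and the peroxide core is built on a small molecule with a terminal alkyne. The demand on the forward step is a palladium/copper alkyne–alkenyl coupling that tolerates a dialkyl peroxyketal and a free acid.

14 ⇒ 12. The C–I bond is cut back to the terminal alkyne. The demand is a syn, anti-Markovnikov hydrometalation followed by iodination with retention, to give only the E alkenyl iodide.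

11 ⇒ 10. No skeletal bond is cut; the C6–OMe bond is treated as exchangeable. Because 11 is the anomerically favoured C6 epimer, C6 needs no control at the moment the ring is made, and a mixture of C6 epimers is an acceptable precursor. The demand is reversible acid-catalysed ionisation at C6 that does not destroy the O–O bond or esterify the acid.

10 ⇒ 9. The ring bond C3–O2 is cut, and in the reverse sense the carboxylate oxygen is re-attached to C3 to give a β-lactone. This turns the C–O–O stereocentre into a lactone stereocentre that catalytic asymmetric synthesis can deliver, removes any protecting group for the acid, and replaces a planar acceptor carbon by a stereospecific sp3 electrophile. The demand is that the peroxide oxygen attacks the alkyl carbon of the lactone with inversion in the 6-exo-tet mode, and not the acyl carbon.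

9 ⇒ 7. Both C6–O bonds (to OOH and to OMe) are cut back to a 1,1-disubstituted alkene, through carbonyl oxide 8. The peroxide oxygens then come from ozone under neutral conditions at low temperature, which a β-lactone and a terminal alkyne tolerate. The demand is that the primary ozonide cleaves towards the disubstituted carbonyl oxide and that methanol traps it.

7 ⇒ 6. The lactone C–C bond between C3 and C4 of the oxetanone and its ring C–O bond are cut in a formal [2+2] sense to an aldehyde and ketene. The only stereocentre that has to be made by a catalyst is thereby placed in a reliable aldehyde addition. The demand is high enantiofacial control on an unbranched aliphatic aldehyde.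

6 ⇒ 5 ⇒ 4. The aldehyde is taken back to an ester and the C=CH2 bond to a ketone. The demand is a methylenation that leaves the ester alone and a partial reduction that stops at the aldehyde.

4 ⇒ 1 + 2. The bond between the ketone carbon and its α-CH2 on the ester side is cut to acid chloride 3 and a zinc homoenolate, both from commercial materials. The demand is an acylation of the organozinc that tolerates a terminal alkyne.

## Other disconnections considered

Alternative 1: (the first that comes to mind) Cut C3–O2 with C3 as the β-carbon of an E enoate. Forward key step: hydroperoxy ketal A1 cyclises by base-mediated intramolecular oxa-Michael addition to give ester A2. Here C3 is created from a planar carbon with nothing in the substrate to bias the face, so A2 would be racemic at C3 unless an enantioselective intramolecular peroxy-Michael addition onto an enoate were developed first. The β-peroxy ester A2 can also reopen by E1cB under the cyclisation conditions, and a final ester hydrolysis is added. The chosen plan makes the same bond from an sp3 stereocentre with inversion and ends as the carboxylate, which cannot reopen.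

Alternative 2: Cut C6–O1 (and C6–OMe). Forward key step: an enantiopure γ-hydroperoxy ketone A3, made by invertive displacement of a secondary sulfonate by a hydroperoxide synthon, is closed with acid in methanol to peroxyketal A4. A β-sulfonyloxy ester would eliminate, so the carboxyl has to travel as a protected primary alcohol, which costs a reduction, a protection, a deprotection and an oxidation in the presence of the peroxide. The intermolecular displacement at a secondary carbon also competes with E2. The chosen plan uses the same inversion logic but lets the carboxylate be the leaving group, so the acid appears directly and the displacement is intramolecular.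

Alternative 3: Cut both C–O bonds of the peroxide at once, with O2 inserted into a ring C–C bond of a cyclobutanol. Forward key step: cyclobutanol A5 undergoes aerobic oxidative ring expansion with Co(acac)2 to the 1,2-dioxan-3-ol A6, followed by O-methylation in acidic methanol. This is an attractive skeletal rearrangement, but C3 passes through a free secondary alkyl radical before it captures O2, so its configuration cannot be controlled and A6 would be racemic; only the C6/C3 relationship could be corrected afterwards. A5 itself needs a 1,2-disubstituted cyclobutanol synthesis, and the terminal alkyne is exposed to peroxyl radicals. The chosen plan keeps C3 in two-electron, stereospecific chemistry.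

Key step: step 6

Assumption on configuration: the SMILES is read as 3S,6R, with OMe and CH2CO2H cis on the 1,2-dioxane.

Assumption on the catalyst of step 4: with unbranched aliphatic aldehydes the L-valinol-derived aluminium triamine catalyst is taken to give the 4S lactone, so the D-valinol-derived (R,R) ligand is specified for the 4R lactone 7.

## Steps

Step 1
Reactants: 1 hex-5-ynoic acid; 2 (3-ethoxy-3-oxopropyl)zinc bromide (0.5 M in THF)
Product: 4 ethyl 4-oxonon-8-ynoate, via hex-5-ynoyl chloride 3 (not isolated)
Conditions: (COCl)2, cat. DMF, CH2Cl2, 0 °C to rt, evaporate; then 2 (1.2 equiv), Pd(PPh3)4 (3 mol%), THF, 0 °C to rt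
Reagents that add atoms: none
Why: Negishi-type acylation of a zinc homoenolate by an acid chloride under zerovalent palladium catalysis should give the γ-keto ester; the alkylzinc halide is too weakly basic to deprotonate the terminal alkyne, and without copper and amine no alkynyl ketone should form.

Step 2
Reactants: 4 ethyl 4-oxonon-8-ynoate
Product: 5 ethyl 4-methylidenenon-8-ynoate
Conditions: Ph3PCH3Br (1.3 equiv), KOt-Bu (1.25 equiv), THF, 0 °C to rt
Reagents that add atoms: methyltriphenylphosphonium bromide, C[P+](c1ccccc1)(c1ccccc1)c1ccccc1.[Br-]
Why: Wittig methylenation is selective for the ketone over the ester, and the unstabilised ylide is not basic enough to deprotonate the terminal alkyne to a useful extent.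

Step 3
Reactants: 5 ethyl 4-methylidenenon-8-ynoate
Product: 6 4-methylidenenon-8-ynal
Conditions: i-Bu2AlH (1.05 equiv), CH2Cl2, −78 °C; MeOH, then aq. potassium sodium tartrate
Reagents that add atoms: none
Why: Partial reduction of an ethyl ester with i-Bu2AlH at −78 °C should stop at the tetrahedral aluminium hemiacetal, which releases the aldehyde on work-up; the alkene and the alkyne are inert at this temperature.

Step 4
Reactants: 6 4-methylidenenon-8-ynal
Product: 7 (4R)-4-(3-methylideneoct-7-yn-1-yl)oxetan-2-one
Conditions: AcBr (1.9 equiv), i-Pr2NEt (1.7 equiv), (R,R)-MeAl[BnN(CH2CH(i-Pr)NTf)2] (10 mol%), CH2Cl2, −50 °C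
Reagents that add atoms: acetyl bromide, CC(=O)Br
Why: Catalytic asymmetric acyl halide–aldehyde cyclocondensation (ketene generated in the flask adds to the aldehyde bound to the chiral trivalent aluminium centre) is well precedented for unbranched aliphatic aldehydes; the lactone stereocentre is set by the catalyst, which shields one face of the coordinated aldehyde.

Step 5
Reactants: 7 (4R)-4-(3-methylideneoct-7-yn-1-yl)oxetan-2-one
Product: 9 (4R)-4-[(3RS)-3-hydroperoxy-3-methoxyoct-7-yn-1-yl]oxetan-2-one, via carbonyl oxide 8 (not isolated)
Conditions: O3 (end-point by Sudan Red 7B), CH2Cl2/MeOH 4:1, −78 °C; N2 purge, concentrate below 20 °C, no reductive work-up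
Reagents that add atoms: ozone, [O-][O+]=O; methanol, CO
Why: Ozonolysis of a 1,1-disubstituted alkene in methanol (Criegee mechanism) cleaves the primary ozonide towards the more substituted carbonyl oxide and formaldehyde, and methanol traps the carbonyl oxide as the α-methoxy hydroperoxide; the electron-poor terminal alkyne reacts far more slowly, the neutral cold medium leaves the lactone intact, and the new C3' centre is formed as both epimers, which is harmless.

Step 6
Reactants: 9 (4R)-4-[(3RS)-3-hydroperoxy-3-methoxyoct-7-yn-1-yl]oxetan-2-one
Product: 10 2-[(3S,6RS)-6-methoxy-6-(pent-4-yn-1-yl)-1,2-dioxan-3-yl]acetic acid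
Conditions: KOt-Bu (1.05 equiv, added slowly), 18-crown-6 (1.1 equiv), THF, 0.01 M, −40 to 0 °C; cold 0.5 M aq. HCl to pH 3
Reagents that add atoms: none
Why: Proposed new method: deprotonation of the hydroperoxide of 9 (pKa about 12) gives a peroxy anion that attacks the lactone carbon C4 from the side opposite the ring oxygen, cleaving the alkyl C–O bond and expelling the carboxylate with release of roughly 23 kcal/mol of ring strain; the closest known reaction types are the invertive C4 opening of 4-alkyl β-lactones by azide, thiolate and carboxylate nucleophiles, the 6-exo opening of oxetanes by tethered hydroperoxides, and the intramolecular alkylation of hydroperoxides by secondary sulfonates. The 1,2-dioxane closes in the 6-exo-tet mode, with the breaking C–O bond outside the new ring, so the collinear O···C–O arrangement is reached through a chair-like transition state. C3 of the dioxane is fixed by the lactone stereocentre alone, clean inversion turning 4R into 3S, while C6 is carried through as both epimers and is settled in step 7. The selectivity needed is alkyl–oxygen over acyl–oxygen attack: intramolecular acyl attack would need an eight-membered cyclic perester, so the tether length secures the site, and high dilution suppresses intermolecular acyl attack. The single equivalent of base is consumed by the far more acidic O–O–H, so the lactone is not enolised, and the four-membered ring holds its C3–H bonds out of anti-periplanar alignment with the C4–O bond, which disfavours elimination. The product leaves the step as a carboxylate, which cannot undergo retro-oxa-Michael opening, so the new stereocentre should not erode.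

Step 7
Reactants: 10 2-[(3S,6RS)-6-methoxy-6-(pent-4-yn-1-yl)-1,2-dioxan-3-yl]acetic acid
Product: 11 2-[(3S,6R)-6-methoxy-6-(pent-4-yn-1-yl)-1,2-dioxan-3-yl]acetic acid
Conditions: camphorsulfonic acid (10 mol%), MeOH (5 equiv), anhydrous CH2Cl2, 0 °C to rt
Reagents that add atoms: methanol, CO
Why: Acid-catalysed peroxyketal exchange ionises C6 reversibly to the cyclic peroxycarbenium ion, and methanol returns until the thermodynamic epimer dominates: axial OMe (anomeric effect) with the pentynyl chain and the CH2CO2H arm both equatorial, which is 6R for 3S; the low methanol concentration is chosen to keep Fischer esterification slow.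

Step 8
Reactants: 12 undec-1-yne
Product: 14 (E)-1-iodoundec-1-ene, via alkenylzirconocene chloride 13 (not isolated)
Conditions: Cp2Zr(H)Cl (1.2 equiv), THF, rt; then I2 (1.2 equiv), 0 °C
Reagents that add atoms: iodine, II
Why: Hydrozirconation of a terminal alkyne is syn and places zirconium on the terminal carbon, and iodinolysis of the C–Zr bond proceeds with retention, so only the E alkenyl iodide is expected.

Step 9
Reactants: 11 2-[(3S,6R)-6-methoxy-6-(pent-4-yn-1-yl)-1,2-dioxan-3-yl]acetic acid; 14 (E)-1-iodoundec-1-ene
Product: 15 2-[(3S,6R)-6-[(6E)-hexadec-6-en-4-yn-1-yl]-6-methoxy-1,2-dioxan-3-yl]acetic acid (CNP0298534.1)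
Conditions: Pd(PPh3)4 (5 mol%), CuI (10 mol%), Et3N (5 equiv), degassed THF, rt; aq. citric acid to pH 4
Reagents that add atoms: none
Why: Sonogashira coupling of a terminal alkyne with an alkenyl iodide runs at room temperature with retention of the E geometry; dialkyl peroxyketals are expected to survive these mild conditions, the acid is carried as its ammonium carboxylate, and neither stereocentre is touched.

## Compound list

1 | hex-5-ynoic acid | OC(=O)CCCC#C | starting material
2 | (3-ethoxy-3-oxopropyl)zinc bromide | CCOC(=O)CC[Zn]Br | starting material
3 | hex-5-ynoyl chloride | ClC(=O)CCCC#C | intermediate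
4 | ethyl 4-oxonon-8-ynoate | CCOC(=O)CCC(=O)CCCC#C | intermediate
5 | ethyl 4-methylidenenon-8-ynoate | CCOC(=O)CCC(=C)CCCC#C | intermediate
6 | 4-methylidenenon-8-ynal | O=CCCC(=C)CCCC#C | intermediate
7 | (4R)-4-(3-methylideneoct-7-yn-1-yl)oxetan-2-one | O=C1C[C@@H](CCC(=C)CCCC#C)O1 | intermediate
8 | (4R)-4-(3-oxooct-7-yn-1-yl)oxetan-2-one O-oxide (carbonyl oxide) | O=C1C[C@@H](CCC(=[O+][O-])CCCC#C)O1 | intermediate
9 | (4R)-4-[(3RS)-3-hydroperoxy-3-methoxyoct-7-yn-1-yl]oxetan-2-one | O=C1C[C@@H](CCC(OC)(OO)CCCC#C)O1 | intermediate
10 | 2-[(3S,6RS)-6-methoxy-6-(pent-4-yn-1-yl)-1,2-dioxan-3-yl]acetic acid | C#CCCCC1(OC)CC[C@@H](CC(=O)O)OO1 | intermediate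
11 | 2-[(3S,6R)-6-methoxy-6-(pent-4-yn-1-yl)-1,2-dioxan-3-yl]acetic acid | C#CCCC[C@]1(OC)CC[C@@H](CC(=O)O)OO1 | intermediate
12 | undec-1-yne | CCCCCCCCCC#C | starting material
13 | chloro[(E)-undec-1-en-1-yl]zirconocene | CCCCCCCCC/C=C/[Zr](Cl)(C1C=CC=C1)C1C=CC=C1 | intermediate
14 | (E)-1-iodoundec-1-ene | CCCCCCCCC/C=C/I | intermediate
15 | 2-[(3S,6R)-6-[(6E)-hexadec-6-en-4-yn-1-yl]-6-methoxy-1,2-dioxan-3-yl]acetic acid | CCCCCCCCC/C=C/C#CCCC[C@]1(OC)CC[C@@H](CC(=O)O)OO1 | target

## Step count and least certain steps

Total step count: 9. Longest linear sequence: 8 (steps 1 to 7 and 9); step 8 is a one-step side branch.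

Step 6 (key step, proposed new method). The most likely failure is attack at the acyl carbon instead of the alkyl carbon, most plausibly intermolecular, which would give peresters and oligomers; the α-effect of a peroxy anion is large towards carbonyl carbon, and only the tether and dilution hold it back. Slow substitution at the secondary carbon would also leave time for base-induced decomposition of the hydroperoxy ketal. Fallback, with known chemistry, from 7 to 10: lactone 7 is reduced with LiBH4 to (3R)-6-methylideneundec-10-yne-1,3-diol F1. The primary hydroxyl is silylated selectively with t-BuPh2SiCl and imidazole to (3R)-1-[(tert-butyldiphenylsilyl)oxy]-6-methylideneundec-10-yn-3-ol F2, and the secondary hydroxyl is converted with MsCl and Et3N into (3R)-1-[(tert-butyldiphenylsilyl)oxy]-6-methylideneundec-10-yn-3-yl methanesulfonate F3. Ozonolysis in CH2Cl2/MeOH as in step 5 should give (3R,6RS)-1-[(tert-butyldiphenylsilyl)oxy]-6-hydroperoxy-6-methoxyundec-10-yn-3-yl methanesulfonate F4. Treatment with KOt-Bu and 18-crown-6 then closes the ring by the established 6-exo-tet alkylation of a hydroperoxide by a secondary sulfonate, with inversion, to tert-butyl{2-[(3S,6RS)-6-methoxy-6-(pent-4-yn-1-yl)-1,2-dioxan-3-yl]ethoxy}diphenylsilane F5. Desilylation with Bu4NF gives 2-[(3S,6RS)-6-methoxy-6-(pent-4-yn-1-yl)-1,2-dioxan-3-yl]ethan-1-ol F6, and oxidation with TEMPO and PhI(OAc)2 in MeCN/H2O returns to the route at 10. The same lactone enantiomer serves, because both ring closures invert the same carbon.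

Step 7. The most likely failure is incomplete convergence accompanied by side reactions of the free acid under the ionising conditions: Fischer esterification, or capture of the C6 cation by the cis carboxyl group to a bridged acyloxy peroxyketal; prolonged acid could also open the peroxyketal. Fallback from 10 to 11: the acid is masked first with Me3SiCHN2 in toluene/MeOH as methyl 2-[(3S,6RS)-6-methoxy-6-(pent-4-yn-1-yl)-1,2-dioxan-3-yl]acetate F10. The ester can be equilibrated in neat acidic methanol without those side reactions to methyl 2-[(3S,6R)-6-methoxy-6-(pent-4-yn-1-yl)-1,2-dioxan-3-yl]acetate F11. Saponification with LiOH in THF/H2O at 0 °C, where hydrolysis should outrun E1cB opening, returns to the route at 11.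

Step 9. The most likely failure is reductive cleavage of the O–O bond by zerovalent palladium, monovalent copper or free phosphine during the coupling. Fallback from 7 to 15, with the coupling moved ahead of the peroxide: 7 and 14 are coupled with Pd(PPh3)4, CuI and i-Pr2NEt to (4R)-4-[(9E)-3-methylidenenonadec-9-en-7-yn-1-yl]oxetan-2-one F7. Ozonolysis with a limiting amount of ozone in CH2Cl2/MeOH, relying on the higher reactivity of the 1,1-disubstituted alkene over the enyne alkene, gives (4R)-4-[(3RS,9E)-3-hydroperoxy-3-methoxynonadec-9-en-7-yn-1-yl]oxetan-2-one F8. Ring closure as in step 6 gives 2-[(3S,6RS)-6-[(6E)-hexadec-6-en-4-yn-1-yl]-6-methoxy-1,2-dioxan-3-yl]acetic acid F9, and equilibration as in step 7 returns to the route at 15. The price is a less selective ozonolysis.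

Step 4. The most likely failure is insufficient enantioselectivity, through a competing uncatalysed ketene addition or through deactivation of the moisture-sensitive aluminium catalyst, or a sense of induction opposite to the one assumed. Fallback from 6 to 7, with the stereocentre taken from a Sharpless epoxidation: Horner–Wadsworth–Emmons reaction of 6 with triethyl phosphonoacetate gives ethyl (2E)-6-methylideneundec-2-en-10-ynoate F12, and i-Bu2AlH reduces it to (2E)-6-methylideneundec-2-en-10-yn-1-ol F13. Epoxidation with Ti(Oi-Pr)4, D-(−)-diethyl tartrate and t-BuOOH gives [(2R,3R)-3-(3-methylideneoct-7-yn-1-yl)oxiran-2-yl]methanol F14. Opening at C2 with NaAlH2(OCH2CH2OMe)2 gives the diol F1 of the first fallback. Selective oxidation of its primary hydroxyl with TEMPO and PhI(OAc)2 in MeCN/H2O gives (3R)-3-hydroxy-6-methylideneundec-10-ynoic acid F15, and lactonisation by carboxyl activation with PhSO2Cl in pyridine, which retains the carbinol configuration, returns to the route at 7.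

## Further compounds

F1 | step 6 | (3R)-6-methylideneundec-10-yne-1,3-diol | OCC[C@H](O)CCC(=C)CCCC#C
F2 | step 6 | (3R)-1-[(tert-butyldiphenylsilyl)oxy]-6-methylideneundec-10-yn-3-ol | CC(C)(C)[Si](c1ccccc1)(c1ccccc1)OCC[C@H](O)CCC(=C)CCCC#C
F3 | step 6 | (3R)-1-[(tert-butyldiphenylsilyl)oxy]-6-methylideneundec-10-yn-3-yl methanesulfonate | CC(C)(C)[Si](c1ccccc1)(c1ccccc1)OCC[C@H](OS(C)(=O)=O)CCC(=C)CCCC#C
F4 | step 6 | (3R,6RS)-1-[(tert-butyldiphenylsilyl)oxy]-6-hydroperoxy-6-methoxyundec-10-yn-3-yl methanesulfonate | CC(C)(C)[Si](c1ccccc1)(c1ccccc1)OCC[C@H](OS(C)(=O)=O)CCC(OC)(OO)CCCC#C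
F5 | step 6 | tert-butyl{2-[(3S,6RS)-6-methoxy-6-(pent-4-yn-1-yl)-1,2-dioxan-3-yl]ethoxy}diphenylsilane | C#CCCCC1(OC)CC[C@@H](CCO[Si](c2ccccc2)(c2ccccc2)C(C)(C)C)OO1
F6 | step 6 | 2-[(3S,6RS)-6-methoxy-6-(pent-4-yn-1-yl)-1,2-dioxan-3-yl]ethan-1-ol | C#CCCCC1(OC)CC[C@@H](CCO)OO1
F7 | step 9 | (4R)-4-[(9E)-3-methylidenenonadec-9-en-7-yn-1-yl]oxetan-2-one | O=C1C[C@@H](CCC(=C)CCCC#C/C=C/CCCCCCCCC)O1
F8 | step 9 | (4R)-4-[(3RS,9E)-3-hydroperoxy-3-methoxynonadec-9-en-7-yn-1-yl]oxetan-2-one | O=C1C[C@@H](CCC(OC)(OO)CCCC#C/C=C/CCCCCCCCC)O1
F9 | step 9 | 2-[(3S,6RS)-6-[(6E)-hexadec-6-en-4-yn-1-yl]-6-methoxy-1,2-dioxan-3-yl]acetic acid | CCCCCCCCC/C=C/C#CCCCC1(OC)CC[C@@H](CC(=O)O)OO1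
F10 | step 7 | methyl 2-[(3S,6RS)-6-methoxy-6-(pent-4-yn-1-yl)-1,2-dioxan-3-yl]acetate | C#CCCCC1(OC)CC[C@@H](CC(=O)OC)OO1
F11 | step 7 | methyl 2-[(3S,6R)-6-methoxy-6-(pent-4-yn-1-yl)-1,2-dioxan-3-yl]acetate | C#CCCC[C@]1(OC)CC[C@@H](CC(=O)OC)OO1
F12 | step 4 | ethyl (2E)-6-methylideneundec-2-en-10-ynoate | CCOC(=O)/C=C/CCC(=C)CCCC#C
F13 | step 4 | (2E)-6-methylideneundec-2-en-10-yn-1-ol | OC/C=C/CCC(=C)CCCC#C
F14 | step 4 | [(2R,3R)-3-(3-methylideneoct-7-yn-1-yl)oxiran-2-yl]methanol | OC[C@H]1O[C@@H]1CCC(=C)CCCC#C
F15 | step 4 | (3R)-3-hydroxy-6-methylideneundec-10-ynoic acid | OC(=O)C[C@H](O)CCC(=C)CCCC#C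
A1 | alternative 1 | methyl (2E)-6-hydroperoxy-6-methoxyundec-2-en-10-ynoate | COC(=O)/C=C/CCC(OC)(OO)CCCC#C
A2 | alternative 1 | methyl 2-[6-methoxy-6-(pent-4-yn-1-yl)-1,2-dioxan-3-yl]acetate (racemic, both C6 epimers) | COC(=O)CC1CCC(OC)(CCCC#C)OO1
A3 | alternative 2 | (3S)-1-[(tert-butyldimethylsilyl)oxy]-3-hydroperoxyundec-10-yn-6-one | C#CCCCC(=O)CC[C@@H](CCO[Si](C)(C)C(C)(C)C)OO
A4 | alternative 2 | tert-butyl{2-[(3S,6R)-6-methoxy-6-(pent-4-yn-1-yl)-1,2-dioxan-3-yl]ethoxy}dimethylsilane | C#CCCC[C@]1(OC)CC[C@@H](CCO[Si](C)(C)C(C)(C)C)OO1
A5 | alternative 3 | ethyl 2-[2-hydroxy-2-(pent-4-yn-1-yl)cyclobutyl]acetate (racemic) | CCOC(=O)CC1CCC1(O)CCCC#C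
A6 | alternative 3 | ethyl 2-[6-hydroxy-6-(pent-4-yn-1-yl)-1,2-dioxan-3-yl]acetate (racemic) | CCOC(=O)CC1CCC(O)(CCCC#C)OO1
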